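**Plan**

1. Numbering used: ring B = C1–C5 plus spiro C6 (Br on C2; Cl and CH3 on C3); ring A = C6–C11 (C7 carries the methylidene carbon C14, C9 the acetate, C10 Br, C11 two CH3).
2. Retrosynthetic cuts, in order: C9–OAc; C9–H (back to the C9 ketone); C9–C10 of ring A (to a C10 gem-dibromide and a C9 N-methoxy-N-methylamide); C7–C8 and C7–C14 (alkenyl triflate coupling; MeLi on a lactone); C3–Cl and C2–Br (through a temporary C7–O–C3 lactone); C6–C1 and C5–C4 (Diels–Alder).
3. Forward order: ring B is made first by Diels–Alder reaction of isoprene with an α-methylene γ-lactone that already holds C7, C6, C11 and C10; ring B is then halogenated, the lactone is unfolded into the C7 and C10 arms, and ring A is closed last.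
4. Feature that makes the ring closure possible: C10 is a neopentyl carbon between quaternary C11 and C9, so a bromo-carbenoid at C10 has no β-hydrogen to lose and sits 1,6 to the C9 carbonyl through C11–C6–C7–C8; acylation there closes ring A and leaves Br on C10 beside a C9 ketone.
5. Stereochemistry: C6 comes from a catalytic asymmetric Diels–Alder reaction; C2 and C3 are relayed from C6 in one bromolactonisation (then O→Cl with retention); C10 is formed in the ring closure without substrate bias, so the 10R ketone is picked by a catalyst-controlled CBS reduction, which also sets C9 cis to C10.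

Key step: step 10

Assumption: the (S)-configured oxazaborolidinium catalyst is taken to give the (5S) lactone 4; if it favours the other face, its (R) enantiomer is used instead.

**Route**

Step 1
Reactants: 1 4,4-dimethyloxolane-2,3-dione (ketopantolactone)
Product: 2 4,4-dimethyl-3-methylideneoxolan-2-one
Conditions: Ph3PCH3Br, KOtBu, THF, 0 °C; then 1, −78 °C → rt
Reagents that add atoms: methyltriphenylphosphonium bromide, C[P+](c1ccccc1)(c1ccccc1)c1ccccc1.[Br-]
Why: Wittig methylenation; the non-enolisable ketone carbonyl next to the lactone carbonyl is much more electrophilic than the lactone carbonyl, so only it should react.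

Step 2
Reactants: 2 4,4-dimethyl-3-methylideneoxolan-2-one; 3 isoprene
Product: 4 (5S)-4,4,8-trimethyl-2-oxaspiro[4.5]dec-7-en-1-one
Conditions: (S)-3,3-diphenyl-1-(2-methylphenyl)tetrahydro-1H,3H-pyrrolo[1,2-c][1,3,2]oxazaborole (20 mol %), HN(SO2CF3)2 (18 mol %), isoprene (5 equiv), CH2Cl2, −40 → −20 °C
Reagents that add atoms: none
Why: Catalytic enantioselective Diels–Alder reaction with "para" regiochemistry (ring methyl 1,4 to the spiro carbon); the protonated oxazaborolidine binds the lactone carbonyl and shields one face of the exocyclic alkene, which sets C6, the only stereocentre formed.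

Step 3
Reactants: 4 (5S)-4,4,8-trimethyl-2-oxaspiro[4.5]dec-7-en-1-one
Product: 6 (1R,4S,6R)-6-bromo-4-(1-hydroxy-2-methylpropan-2-yl)-1-methyl-2-oxabicyclo[2.2.2]octan-3-one, via lithium hydroxy carboxylate 5 (not isolated)
Conditions: LiOH, THF/H2O, rt; then NaHCO3, N-bromosuccinimide, 0 °C
Reagents that add atoms: lithium hydroxide, [Li+].[OH-]; N-bromosuccinimide, O=C1CCC(=O)N1Br
Why: Bromolactonisation; the C7 carboxylate on C6 can reach the tertiary C3 (Markovnikov) only across its own face and bromine adds anti at C2, so C2 and C3 are both set from C6 in one event through the temporary bicyclic lactone.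

Step 4
Reactants: 6 (1R,4S,6R)-6-bromo-4-(1-hydroxy-2-methylpropan-2-yl)-1-methyl-2-oxabicyclo[2.2.2]octan-3-one
Product: 8 (5S,7R,8R)-7-bromo-8-chloro-4,4,8-trimethyl-2-oxaspiro[4.5]decan-1-one, via chloro hydroxy acid 7 (not isolated)
Conditions: HCl (4 M in dioxane), CH2Cl2, 0 °C → rt
Reagents that add atoms: hydrogen chloride, Cl
Why: Acid cleavage of the tertiary alkyl–oxygen bond of the lactone gives a C3 cation bridged by the C2 bromine on the opposite face, chloride opens it at C3 from the face the oxygen left (retention, trans Br/Cl), and the freed acid relactonises onto the primary alcohol.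

Step 5
Reactants: 8 (5S,7R,8R)-7-bromo-8-chloro-4,4,8-trimethyl-2-oxaspiro[4.5]decan-1-one
Product: 9 1-[(1S,3R,4R)-3-bromo-4-chloro-1-(1-hydroxy-2-methylpropan-2-yl)-4-methylcyclohexyl]ethan-1-one (in equilibrium with its cyclic hemiketal)
Conditions: MeLi (1.1 equiv), THF, −78 °C; then aq. NH4Cl
Reagents that add atoms: methyllithium, [Li]C
Why: Single addition of MeLi to a hindered lactone; the lithium hemiketal persists at −78 °C, so the methyl ketone level is reached and the new methyl is the future C14.

Step 6
Reactants: 9 1-[(1S,3R,4R)-3-bromo-4-chloro-1-(1-hydroxy-2-methylpropan-2-yl)-4-methylcyclohexyl]ethan-1-one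
Product: 10 2-[(1S,3R,4R)-1-acetyl-3-bromo-4-chloro-4-methylcyclohexyl]-2-methylpropanal
Conditions: Dess–Martin periodinane, NaHCO3, CH2Cl2, rt
Reagents that add atoms: none
Why: Oxidation of the primary alcohol of the open hydroxy ketone form; the tertiary hemiketal OH cannot be oxidised, so the equilibrium should drain to the keto aldehyde.

Step 7
Reactants: 10 2-[(1S,3R,4R)-1-acetyl-3-bromo-4-chloro-4-methylcyclohexyl]-2-methylpropanal
Product: 11 1-[(1S,3R,4R)-3-bromo-4-chloro-1-(1,1-dibromo-2-methylpropan-2-yl)-4-methylcyclohexyl]ethan-1-one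
Conditions: P(OPh)3, Br2, CH2Cl2, −78 °C; then 10, −78 °C → rt
Reagents that add atoms: bromine, BrBr
Why: Deoxygenative gem-dibromination of an aldehyde by triphenyl phosphite dibromide; the non-enolisable aldehyde should react well before the hindered methyl ketone.

Step 8
Reactants: 11 1-[(1S,3R,4R)-3-bromo-4-chloro-1-(1,1-dibromo-2-methylpropan-2-yl)-4-methylcyclohexyl]ethan-1-one
Product: 12 1-[(1S,3R,4R)-3-bromo-4-chloro-1-(1,1-dibromo-2-methylpropan-2-yl)-4-methylcyclohexyl]ethenyl trifluoromethanesulfonate
Conditions: KN(SiMe3)2 (1.05 equiv), THF, −78 °C; then PhN(SO2CF3)2, −78 → 0 °C; then aq. NH4Cl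
Reagents that add atoms: N-phenylbis(trifluoromethanesulfonimide), O=S(=O)(N(c1ccccc1)S(=O)(=O)C(F)(F)F)C(F)(F)F
Why: Enolate O-triflation; the ketone can enolise only toward its methyl group because C6 is quaternary, so the 1,1-disubstituted alkenyl triflate (C7=C14) is the only regioisomer possible.

Step 9
Reactants: 12 1-[(1S,3R,4R)-3-bromo-4-chloro-1-(1,1-dibromo-2-methylpropan-2-yl)-4-methylcyclohexyl]ethenyl trifluoromethanesulfonate; 13 2-bromo-N-methoxy-N-methylacetamide
Product: 15 3-[(1R,3R,4R)-3-bromo-4-chloro-1-(1,1-dibromo-2-methylpropan-2-yl)-4-methylcyclohexyl]-N-methoxy-N-methylbut-3-enamide, via zinc reagent 14 (not isolated)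
Conditions: 13, Zn, THF, 40 °C; solution of 14 decanted from excess Zn; then 12, Pd(PPh3)4 (5 mol %), THF, 50 °C
Reagents that add atoms: none
Why: Negishi-type cross-coupling of a Reformatsky zinc reagent with an alkenyl triflate; it forms C7–C8 and delivers the C7 methylidene and the C9 acyl group under conditions that leave the alkyl halides alone.

Step 10
Reactants: 15 3-[(1R,3R,4R)-3-bromo-4-chloro-1-(1,1-dibromo-2-methylpropan-2-yl)-4-methylcyclohexyl]-N-methoxy-N-methylbut-3-enamide
Product: 18 (2R,3R,6R,10R)-2,10-dibromo-3-chloro-3,11,11-trimethyl-7-methylidenespiro[5.5]undecan-9-one, via lithium carbenoid 16 (not isolated), via lithium hemiaminal 17 (not isolated)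
Conditions: MeLi·LiBr (1.1 equiv), THF/Et2O, −95 → −78 °C; then aq. NH4Cl at −78 °C
Reagents that add atoms: none
Why: Proposed new method: Br/Li exchange at the gem-dibromide gives the α-bromoalkyllithium 16, whose C10 attacks the tethered amide carbonyl C9, and the chelated tetrahedral adduct 17 survives until the quench and only then collapses to the α-bromo ketone, so no second addition can occur. The closest known reaction is the Barbier-type acylation of bromomethyllithium (from CH2Br2 and MeLi·LiBr) by N-methoxy-N-methylamides to give bromomethyl ketones; here it is made intramolecular and run on a secondary carbenoid. Ring A closes in a 6-exo-trig mode, helped by the gem-dimethyl C11 and quaternary C6 (Thorpe–Ingold effect), and the quaternary C11 denies the carbenoid the usual 1,2-hydride-shift decomposition. C10 is the only new stereocentre and nothing in the substrate controls it, because the two ring B arms on the spiro carbon differ only at remote atoms; the C10 epimer of 18 is therefore expected alongside it, the pair is carried on unseparated, and catalyst control in step 11 picks 18. The step needs exchange at the gem-dibromide rather than at the secondary C2–Br or tertiary C3–Cl, and acylation before deprotonation at C8; the far faster exchange of gem-dibromides, the weak kinetic basicity of MeLi at low temperature and the chelation-assisted intramolecular attack should secure this.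

Step 11
Reactants: 18 (2R,3R,6R,10R)-2,10-dibromo-3-chloro-3,11,11-trimethyl-7-methylidenespiro[5.5]undecan-9-one
Product: 19 (2R,3R,6R,9S,10R)-2,10-dibromo-3-chloro-3,11,11-trimethyl-7-methylidenespiro[5.5]undecan-9-ol
Conditions: (R)-1-methyl-3,3-diphenyltetrahydro-1H,3H-pyrrolo[1,2-c][1,3,2]oxazaborole (20 mol %), catecholborane (0.55 equiv relative to the total bromo ketone from step 10), toluene/CH2Cl2, −78 → −40 °C; then chromatography
Reagents that add atoms: none
Why: Corey–Bakshi–Shibata reduction under catalyst control; with the C10 side as the large group the (R)-catalyst gives 9S, which for 18 is also the equatorial attack favoured by the substrate (axial attack is blocked by the axial C11 methyl) and puts OH axial and cis to the equatorial C10–Br, so 18 should be reduced fast while its mismatched C10 epimer stays a ketone and is removed by chromatography.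

Step 12
Reactants: 19 (2R,3R,6R,9S,10R)-2,10-dibromo-3-chloro-3,11,11-trimethyl-7-methylidenespiro[5.5]undecan-9-ol
Product: 20 (2R,3R,6R,9S,10R)-2,10-dibromo-3-chloro-3,11,11-trimethyl-7-methylidenespiro[5.5]undecan-9-yl acetate
Conditions: Ac2O, pyridine, 4-(dimethylamino)pyridine (cat.), CH2Cl2, rt
Reagents that add atoms: acetic anhydride, CC(=O)OC(C)=O
Why: Nucleophile-catalysed acetylation of the hindered axial secondary alcohol; no stereocentre is touched.

**Compound list**

1 | 4,4-dimethyloxolane-2,3-dione (ketopantolactone) | O=C1OCC(C)(C)C1=O | starting material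
2 | 4,4-dimethyl-3-methylideneoxolan-2-one | C=C1C(=O)OCC1(C)C | intermediate
3 | isoprene (2-methylbuta-1,3-diene) | C=CC(C)=C | starting material
4 | (5S)-4,4,8-trimethyl-2-oxaspiro[4.5]dec-7-en-1-one | O=C1OCC(C)(C)[C@@]12CCC(C)=CC2 | intermediate
5 | lithium (1S)-1-(1-hydroxy-2-methylpropan-2-yl)-4-methylcyclohex-3-ene-1-carboxylate (not isolated) | [Li+].[O-]C(=O)[C@@]1(C(C)(C)CO)CCC(C)=CC1 | intermediate
6 | (1R,4S,6R)-6-bromo-4-(1-hydroxy-2-methylpropan-2-yl)-1-methyl-2-oxabicyclo[2.2.2]octan-3-one | OCC(C)(C)[C@@]12CC[C@@](C)(OC1=O)[C@H](Br)C2 | intermediate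
7 | (1S,3R,4R)-3-bromo-4-chloro-1-(1-hydroxy-2-methylpropan-2-yl)-4-methylcyclohexane-1-carboxylic acid (not isolated) | OC(=O)[C@@]1(C(C)(C)CO)CC[C@@](C)(Cl)[C@H](Br)C1 | intermediate
8 | (5S,7R,8R)-7-bromo-8-chloro-4,4,8-trimethyl-2-oxaspiro[4.5]decan-1-one | O=C1OCC(C)(C)[C@@]12CC[C@@](C)(Cl)[C@H](Br)C2 | intermediate
9 | 1-[(1S,3R,4R)-3-bromo-4-chloro-1-(1-hydroxy-2-methylpropan-2-yl)-4-methylcyclohexyl]ethan-1-one (open form of the cyclic hemiketal) | CC(=O)[C@@]1(C(C)(C)CO)CC[C@@](C)(Cl)[C@H](Br)C1 | intermediate
10 | 2-[(1S,3R,4R)-1-acetyl-3-bromo-4-chloro-4-methylcyclohexyl]-2-methylpropanal | CC(=O)[C@@]1(C(C)(C)C=O)CC[C@@](C)(Cl)[C@H](Br)C1 | intermediate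
11 | 1-[(1S,3R,4R)-3-bromo-4-chloro-1-(1,1-dibromo-2-methylpropan-2-yl)-4-methylcyclohexyl]ethan-1-one | CC(=O)[C@@]1(C(C)(C)C(Br)Br)CC[C@@](C)(Cl)[C@H](Br)C1 | intermediate
12 | 1-[(1S,3R,4R)-3-bromo-4-chloro-1-(1,1-dibromo-2-methylpropan-2-yl)-4-methylcyclohexyl]ethenyl trifluoromethanesulfonate | C=C(OS(=O)(=O)C(F)(F)F)[C@@]1(C(C)(C)C(Br)Br)CC[C@@](C)(Cl)[C@H](Br)C1 | intermediate
13 | 2-bromo-N-methoxy-N-methylacetamide | CON(C)C(=O)CBr | starting material
14 | bromo[2-[methoxy(methyl)amino]-2-oxoethyl]zinc (not isolated) | CON(C)C(=O)C[Zn]Br | intermediate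
15 | 3-[(1R,3R,4R)-3-bromo-4-chloro-1-(1,1-dibromo-2-methylpropan-2-yl)-4-methylcyclohexyl]-N-methoxy-N-methylbut-3-enamide | C=C(CC(=O)N(C)OC)[C@@]1(C(C)(C)C(Br)Br)CC[C@@](C)(Cl)[C@H](Br)C1 | intermediate
16 | α-bromoalkyllithium from 15, Li and Br on C10, C10 configurationally labile (not isolated) | C=C(CC(=O)N(C)OC)[C@@]1(C(C)(C)C([Li])Br)CC[C@@](C)(Cl)[C@H](Br)C1 | intermediate
17 | lithium alkoxide of the C9 N-methoxy-N-methyl hemiaminal of 18, both configurations at C9 (not isolated) | C=C1CC(O[Li])(N(C)OC)[C@H](Br)C(C)(C)[C@@]12CC[C@@](C)(Cl)[C@H](Br)C2 | intermediate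
18 | (2R,3R,6R,10R)-2,10-dibromo-3-chloro-3,11,11-trimethyl-7-methylidenespiro[5.5]undecan-9-one | C=C1CC(=O)[C@H](Br)C(C)(C)[C@@]12CC[C@@](C)(Cl)[C@H](Br)C2 | intermediate
19 | (2R,3R,6R,9S,10R)-2,10-dibromo-3-chloro-3,11,11-trimethyl-7-methylidenespiro[5.5]undecan-9-ol | C=C1C[C@H](O)[C@H](Br)C(C)(C)[C@@]12CC[C@@](C)(Cl)[C@H](Br)C2 | intermediate
20 | (2R,3R,6R,9S,10R)-2,10-dibromo-3-chloro-3,11,11-trimethyl-7-methylidenespiro[5.5]undecan-9-yl acetate | C=C1C[C@H](OC(C)=O)[C@H](Br)C(C)(C)[C@@]12CC[C@@](C)(Cl)[C@H](Br)C2 | target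

**Count and risks**

Total steps: 12. Longest linear sequence: 12 steps (1 → 20).

Steps most likely to fail:

First, step 10. The carbenoid may decompose by α-elimination and methyl shift before the ring closes, or the amide may be deprotonated at C8 or attacked by MeLi. The fallback closes the same C9–C10 bond by ring-closing metathesis of an enol ether and sets out from keto aldehyde 10. Selective Wittig methylenation of the aldehyde (Ph3P=CH2, THF, −78 °C) should give 1-[(1S,3R,4R)-3-bromo-4-chloro-4-methyl-1-(2-methylbut-3-en-2-yl)cyclohexyl]ethan-1-one F1. Enol triflation as in step 8 gives 1-[(1S,3R,4R)-3-bromo-4-chloro-4-methyl-1-(2-methylbut-3-en-2-yl)cyclohexyl]ethenyl trifluoromethanesulfonate F2. 3-Bromo-2-methoxyprop-1-ene and Zn in THF give bromo(2-methoxyprop-2-en-1-yl)zinc F3. Its coupling with F2 under Pd(PPh3)4 (5 mol %) in THF at 40 °C gives 2-[(1R,3R,4R)-3-bromo-4-chloro-4-methyl-1-(2-methylbut-3-en-2-yl)cyclohexyl]-4-methoxypenta-1,4-diene F4, in which the C9 oxygen and the C9 alkene terminus are in place with no regiochemical question. The second-generation Grubbs catalyst in toluene at 80 °C closes ring A between the vinyl group and the enol ether to (2R,3R,6R)-2-bromo-3-chloro-9-methoxy-3,11,11-trimethyl-7-methylidenespiro[5.5]undec-9-ene F5. N-Bromosuccinimide in THF/H2O at 0 °C brominates F5 at C10 and releases the ketone, and the route is rejoined at bromo ketone 18 (again formed with its C10 epimer) before step 11.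

Second, step 4. The C3 cation may lose a proton to give alkenes, or chloride capture in the protic medium may not be stereospecific, which would erode C3. The fallback sets out from bromo lactone 6 and replaces protic ionisation by a stepwise route through an isolated alcohol. Catalytic camphorsulfonic acid in CH2Cl2 moves the acyl group onto the primary alcohol and gives (5S,7R,8R)-7-bromo-8-hydroxy-4,4,8-trimethyl-2-oxaspiro[4.5]decan-1-one F6. SOCl2 in Et2O at −20 °C then converts the tertiary alcohol through its chlorosulfite into the chloride, with the bromine on the opposite face guiding chloride return. The route is rejoined at 8.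

Third, step 11. The catalyst may not distinguish the two C10 epimers well enough, so that both ketones are reduced and diastereomers that are hard to separate are carried on. The fallback sets out from 18 as it comes from step 10, that is together with its C10 epimer, and replaces catalyst control by substrate-controlled reduction followed by enzymatic resolution. LiBH(sBu)3 in THF at −78 °C should reduce both ketones by equatorial attack and give 19 and, from the epimer, (2R,3R,6R,9R,10S)-2,10-dibromo-3-chloro-3,11,11-trimethyl-7-methylidenespiro[5.5]undecan-9-ol F7. Lipase from Burkholderia cepacia with vinyl acetate in tert-butyl methyl ether should then acylate the 9R alcohol selectively to (2R,3R,6R,9R,10S)-2,10-dibromo-3-chloro-3,11,11-trimethyl-7-methylidenespiro[5.5]undecan-9-yl acetate F8 and leave 19. Alcohol 19 is separated from the ester by chromatography and rejoins the route at 19, before step 12.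

Further compounds
F1 | step 10 | 1-[(1S,3R,4R)-3-bromo-4-chloro-4-methyl-1-(2-methylbut-3-en-2-yl)cyclohexyl]ethan-1-one | CC(=O)[C@@]1(C(C)(C)C=C)CC[C@@](C)(Cl)[C@H](Br)C1
F2 | step 10 | 1-[(1S,3R,4R)-3-bromo-4-chloro-4-methyl-1-(2-methylbut-3-en-2-yl)cyclohexyl]ethenyl trifluoromethanesulfonate | C=C(OS(=O)(=O)C(F)(F)F)[C@@]1(C(C)(C)C=C)CC[C@@](C)(Cl)[C@H](Br)C1
F3 | step 10 | bromo(2-methoxyprop-2-en-1-yl)zinc | COC(=C)C[Zn]Br
F4 | step 10 | 2-[(1R,3R,4R)-3-bromo-4-chloro-4-methyl-1-(2-methylbut-3-en-2-yl)cyclohexyl]-4-methoxypenta-1,4-diene | C=C(CC(=C)OC)[C@@]1(C(C)(C)C=C)CC[C@@](C)(Cl)[C@H](Br)C1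
F5 | step 10 | (2R,3R,6R)-2-bromo-3-chloro-9-methoxy-3,11,11-trimethyl-7-methylidenespiro[5.5]undec-9-ene | C=C1CC(OC)=CC(C)(C)[C@@]12CC[C@@](C)(Cl)[C@H](Br)C2
F6 | step 4 | (5S,7R,8R)-7-bromo-8-hydroxy-4,4,8-trimethyl-2-oxaspiro[4.5]decan-1-one | O=C1OCC(C)(C)[C@@]12CC[C@@](C)(O)[C@H](Br)C2
F7 | step 11 | (2R,3R,6R,9R,10S)-2,10-dibromo-3-chloro-3,11,11-trimethyl-7-methylidenespiro[5.5]undecan-9-ol | C=C1C[C@@H](O)[C@@H](Br)C(C)(C)[C@@]12CC[C@@](C)(Cl)[C@H](Br)C2
F8 | step 11 | (2R,3R,6R,9R,10S)-2,10-dibromo-3-chloro-3,11,11-trimethyl-7-methylidenespiro[5.5]undecan-9-yl acetate | C=C1C[C@@H](OC(C)=O)[C@@H](Br)C(C)(C)[C@@]12CC[C@@](C)(Cl)[C@H](Br)C2
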